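**Retrosynthetic overview**

- The target is (2S)-6-geranylhesperetin. Ring A carries OH, geranyl, OH and H at C5, C6, C7 and C8, which is the pattern of the bis-silyl dienol ether of methyl 2-geranylacetoacetate; C4a and C8a are the α- and β-carbons of the ring C enone.
- Key disconnection: C4a–C5 and C8–C8a. Ring A is built last on a (2S)-2-aryl-5-(phenylsulfinyl)-2,3-dihydropyran-4-one by [4+2] addition, loss of PhSOH and loss of methanol. O1 and C2 already sit in ring C, so neither a C6/C8 choice nor ring A protection arises.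
- Ring C and its C2 centre come from an asymmetric hetero-Diels–Alder reaction of silylated isovanillin with Danishefsky's diene, followed by C5 sulfenylation and S-oxidation. The diene comes from methyl acetoacetate and geranyl bromide.
- Order of ring formation: ring B is bought, ring C is closed in step 2, ring A in step 8; desilylation ends the route.

Key step: step 8

Assumption: (S)-BINOL/Ti(OiPr)4 is taken to direct the diene to the Si face of the aryl aldehyde, the sense this catalyst shows in aldehyde allylation; if the (2R)-pyranone were found, (R)-BINOL would be used with no other change.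

Remark: flavanone numbering (O1, C2 … C8a) is used for all bicyclic compounds; geranyl is (2E)-3,7-dimethylocta-2,6-dien-1-yl; "aryl" in short names is 4-methoxy-3-(triisopropylsilyloxy)phenyl.

**Route**

Step 1
Reactants: 1 isovanillin
Product: 2 4-methoxy-3-(triisopropylsilyloxy)benzaldehyde
Conditions: iPr3SiCl, imidazole, DMF, 25 °C
Reagents that add atoms: triisopropylsilyl chloride, CC(C)[Si](Cl)(C(C)C)C(C)C
Why: Imidazole-mediated silyl ether formation at the only phenol; the hindered silyl ether is chosen to survive CF3CO2H, the sulfenylation, the peracid and the acidic work-up of step 8.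

Step 2
Reactants: 2 4-methoxy-3-(triisopropylsilyloxy)benzaldehyde; 3 (E)-1-methoxy-3-(trimethylsilyloxy)buta-1,3-diene
Product: 5 (S)-2-[4-methoxy-3-(triisopropylsilyloxy)phenyl]-2,3-dihydro-4H-pyran-4-one, via Mukaiyama aldol adduct 4 (not isolated)
Conditions: (S)-BINOL (20 mol %), Ti(OiPr)4 (10 mol %), 4 Å MS, Et2O, −20 °C; then CF3CO2H, CH2Cl2, 0 °C
Reagents that add atoms: none
Why: Keck-type hetero-Diels–Alder reaction, that is a titanium BINOLate-catalysed Mukaiyama aldol addition followed by acid-induced cyclisation with loss of methanol; the chiral titanium complex shields one face of the bound aldehyde and so should set C2 as (S).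

Step 3
Reactants: 5 (S)-2-[4-methoxy-3-(triisopropylsilyloxy)phenyl]-2,3-dihydro-4H-pyran-4-one
Product: 7 (S)-2-[4-methoxy-3-(triisopropylsilyloxy)phenyl]-5-(phenylthio)-2,3-dihydro-4H-pyran-4-one, via chloro sulfide adduct 6 (not isolated)
Conditions: PhSH, N-chlorosuccinimide, CH2Cl2, 0 °C; then 5, −78 °C; then Et3N, −78 → 0 °C
Reagents that add atoms: benzenesulfenyl chloride, ClSc1ccccc1; benzenethiol, Sc1ccccc1; N-chlorosuccinimide, O=C1CCC(=O)N1Cl
Why: Electrophilic sulfenylation of the vinylogous ester at its nucleophilic α-carbon C5 by addition of PhSCl (made in the flask from the thiol and N-chlorosuccinimide, which supply the PhS group of 7 and the chlorine of 6) across the enol ether bond, followed by Et3N-induced loss of HCl (addition–elimination); C2 is not touched.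

Step 4
Reactants: 7 (S)-2-[4-methoxy-3-(triisopropylsilyloxy)phenyl]-5-(phenylthio)-2,3-dihydro-4H-pyran-4-one
Product: 8 (2S)-2-[4-methoxy-3-(triisopropylsilyloxy)phenyl]-5-(phenylsulfinyl)-2,3-dihydro-4H-pyran-4-one (mixture at sulfur)
Conditions: mCPBA (1.0 equiv), CH2Cl2, −78 → −40 °C
Reagents that add atoms: 3-chloroperbenzoic acid, OOC(=O)c1cccc(Cl)c1
Why: Chemoselective sulfide-to-sulfoxide oxidation with one equivalent of peracid at low temperature, the push-pull enone bond and the silyl ether being inert; the sulfur configuration is left mixed because the group is lost in step 8.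

Step 5
Reactants: 9 methyl acetoacetate; 10 geranyl bromide
Product: 11 methyl 2-geranylacetoacetate (racemic)
Conditions: NaH, THF, 0 °C; then 10, 0 → 25 °C (9 in excess)
Reagents that add atoms: none
Why: Acetoacetic ester alkylation, an SN2 C-alkylation of the sodium enolate with the primary allylic bromide; the excess of 9 limits dialkylation and the (E)-alkene is retained.

Step 6
Reactants: 11 methyl 2-geranylacetoacetate
Product: 12 methyl 2-geranyl-3-(trimethylsilyloxy)but-2-enoate (E/Z mixture)
Conditions: Me3SiCl, Et3N, PhMe, 25 °C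
Reagents that add atoms: chlorotrimethylsilane, C[Si](C)(C)Cl
Why: Amine-mediated O-silylation of the enolised β-keto ester (soft enolisation) gives the conjugated silyl enol ether, as is usual for 2-alkyl acetoacetates.

Step 7
Reactants: 12 methyl 2-geranyl-3-(trimethylsilyloxy)but-2-enoate
Product: 13 1-methoxy-2-geranyl-1,3-bis(trimethylsilyloxy)buta-1,3-diene
Conditions: LiN(iPr)2, THF, −78 °C; then Me3SiCl, −78 → 20 °C; non-aqueous work-up, used crude
Reagents that add atoms: chlorotrimethylsilane, C[Si](C)(C)Cl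
Why: Chan-type diene synthesis: kinetic γ-deprotonation of the β-silyloxy enoate at the C4 methyl group and O-silylation of the ester dienolate give the 1,3-bis(silyloxy)diene.

Step 8
Reactants: 8 (2S)-2-[4-methoxy-3-(triisopropylsilyloxy)phenyl]-5-(phenylsulfinyl)-2,3-dihydro-4H-pyran-4-one; 13 1-methoxy-2-geranyl-1,3-bis(trimethylsilyloxy)buta-1,3-diene
Product: 17 (2S)-6-geranyl-5,7-dihydroxy-4'-methoxy-3'-(triisopropylsilyloxy)flavanone, via cycloadduct 14 (not isolated), via ketal 15 (not isolated), via bis-silyl ether 16 (not isolated)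
Conditions: 13 (3 equiv), PhMe, 0 → 25 °C, then 80 °C; then AcOH, THF/H2O, 25 °C
Reagents that add atoms: none
Why: Proposed new method: the electron-rich ketene acetal diene 13 should add to the C5=C6 bond of 8, made electrophilic at C6 by the keto and sulfinyl groups on C5, in an asynchronous [4+2] cycloaddition (or a Mukaiyama–Michael addition followed by collapse of the ion pair) that joins the CH2 terminus of the diene to C6 (future C8a) and the ketene acetal carbon to C5 (future C4a), closing ring A as a six-membered carbocycle to give 14. The cis ring fusion puts H8a syn to the sulfinyl group, so thermal syn elimination of PhSOH should give 15, 1,4-elimination of methanol aromatises ring A to 16, and mild acid cleaves the two aryl trimethylsilyl ethers. The closest known reaction type is the Diels–Alder, sulfoxide elimination and aromatisation sequence of 1,1,3-trioxygenated dienes with sulfinyl quinones and 2-sulfinyl cycloalkenones; it has not been shown on a 5-sulfinyl-2,3-dihydropyran-4-one. No new stereocentre survives the aromatisation and C2 is a spectator. The step needs regioselectivity, secured by pairing the nucleophilic CH2 terminus of the diene with the doubly activated β-carbon C6, and it needs the second bond to form at the ketene acetal carbon, the only terminus that gives a six-membered ring, before silyl transfer traps an open Michael adduct; neutral conditions are chosen so that no enolate lives long enough to expel O1.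

Step 9
Reactants: 17 (2S)-6-geranyl-5,7-dihydroxy-4'-methoxy-3'-(triisopropylsilyloxy)flavanone
Product: 18 (2S)-6-geranyl-3',5,7-trihydroxy-4'-methoxyflavanone (target, CNP0264411.1)
Conditions: Bu4NF, AcOH (1:1), THF, 0 °C
Reagents that add atoms: none
Why: Fluoride desilylation of the aryl silyl ether, buffered with AcOH so that no phenoxide or enolate can open ring C and erode the C2 configuration.

**Compound list**

1 | isovanillin | COc1ccc(C=O)cc1O | starting material
2 | 4-methoxy-3-(triisopropylsilyloxy)benzaldehyde | COc1ccc(C=O)cc1O[Si](C(C)C)(C(C)C)C(C)C | intermediate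
3 | (E)-1-methoxy-3-(trimethylsilyloxy)buta-1,3-diene | CO/C=C/C(=C)O[Si](C)(C)C | starting material
4 | (S,E)-1-methoxy-5-aryl-5-(trimethylsilyloxy)pent-1-en-3-one, Mukaiyama aldol adduct | CO/C=C/C(=O)C[C@H](O[Si](C)(C)C)c1ccc(OC)c(O[Si](C(C)C)(C(C)C)C(C)C)c1 | intermediate (not isolated)
5 | (S)-2-[4-methoxy-3-(triisopropylsilyloxy)phenyl]-2,3-dihydro-4H-pyran-4-one | COc1ccc([C@@H]2CC(=O)C=CO2)cc1O[Si](C(C)C)(C(C)C)C(C)C | intermediate
6 | (2S)-2-aryl-6-chloro-5-(phenylthio)tetrahydropyran-4-one, C5 and C6 unassigned | COc1ccc([C@@H]2CC(=O)C(Sc3ccccc3)C(Cl)O2)cc1O[Si](C(C)C)(C(C)C)C(C)C | intermediate (not isolated)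
7 | (S)-2-[4-methoxy-3-(triisopropylsilyloxy)phenyl]-5-(phenylthio)-2,3-dihydro-4H-pyran-4-one | COc1ccc([C@@H]2CC(=O)C(Sc3ccccc3)=CO2)cc1O[Si](C(C)C)(C(C)C)C(C)C | intermediate
8 | (2S)-2-[4-methoxy-3-(triisopropylsilyloxy)phenyl]-5-(phenylsulfinyl)-2,3-dihydro-4H-pyran-4-one, mixture at sulfur | COc1ccc([C@@H]2CC(=O)C(=CO2)S(=O)c2ccccc2)cc1O[Si](C(C)C)(C(C)C)C(C)C | intermediate
9 | methyl acetoacetate | COC(=O)CC(C)=O | starting material
10 | geranyl bromide | CC(C)=CCC/C(C)=C/CBr | starting material
11 | methyl 2-geranylacetoacetate, racemic | COC(=O)C(C/C=C(\C)CCC=C(C)C)C(C)=O | intermediate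
12 | methyl 2-geranyl-3-(trimethylsilyloxy)but-2-enoate, E/Z mixture | COC(=O)C(C/C=C(\C)CCC=C(C)C)=C(C)O[Si](C)(C)C | intermediate
13 | 1-methoxy-2-geranyl-1,3-bis(trimethylsilyloxy)buta-1,3-diene | COC(O[Si](C)(C)C)=C(C/C=C(\C)CCC=C(C)C)C(=C)O[Si](C)(C)C | intermediate
14 | cis-fused cycloadduct, (2S)-2-aryl-6-geranyl-5-methoxy-4a-(phenylsulfinyl)-5,7-bis(trimethylsilyloxy)-2,3,4a,5,8,8a-hexahydrochromen-4-one, new centres unassigned | COc1ccc([C@@H]2CC(=O)C3(S(=O)c4ccccc4)C(CC(O[Si](C)(C)C)=C(C/C=C(\C)CCC=C(C)C)C3(OC)O[Si](C)(C)C)O2)cc1O[Si](C(C)C)(C(C)C)C(C)C | intermediate (not isolated)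
15 | (2S)-2-aryl-6-geranyl-5-methoxy-5,7-bis(trimethylsilyloxy)-2,3,5,8-tetrahydrochromen-4-one | COc1ccc([C@@H]2CC(=O)C3=C(CC(O[Si](C)(C)C)=C(C/C=C(\C)CCC=C(C)C)C3(OC)O[Si](C)(C)C)O2)cc1O[Si](C(C)C)(C(C)C)C(C)C | intermediate (not isolated)
16 | (2S)-6-geranyl-4'-methoxy-3'-(triisopropylsilyloxy)-5,7-bis(trimethylsilyloxy)flavanone | COc1ccc([C@@H]2CC(=O)c3c(cc(O[Si](C)(C)C)c(C/C=C(\C)CCC=C(C)C)c3O[Si](C)(C)C)O2)cc1O[Si](C(C)C)(C(C)C)C(C)C | intermediate (not isolated)
17 | (2S)-6-geranyl-5,7-dihydroxy-4'-methoxy-3'-(triisopropylsilyloxy)flavanone | COc1ccc([C@@H]2CC(=O)c3c(cc(O)c(C/C=C(\C)CCC=C(C)C)c3O)O2)cc1O[Si](C(C)C)(C(C)C)C(C)C | intermediate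
18 | (2S)-6-geranyl-3',5,7-trihydroxy-4'-methoxyflavanone | COc1ccc([C@@H]2CC(=O)c3c(cc(O)c(C/C=C(\C)CCC=C(C)C)c3O)O2)cc1O | target

**Step count**

Total: 9 steps. Longest linear sequence: 6 steps (1, 2, 3, 4, 8, 9); the diene branch (5, 6, 7) joins at step 8.

**Steps most likely to fail**

1. Step 8. The hindered diene may add too slowly to the deactivated vinylogous ester; the addition may stop at the open Michael stage; or an enolate formed on the way may expel O1, open ring C and aromatise without the ring oxygen.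
Fallback (known chalcone chemistry; sets out from geranyl bromide 10 and isovanillin 1, returns at 18). Commercial 2,4,6-trihydroxyacetophenone is C-geranylated with 10 (DBU, THF, 25 °C) to 3-geranyl-2,4,6-trihydroxyacetophenone F1. MOMCl/iPr2NEt converts it into 3-geranyl-2-hydroxy-4,6-bis(methoxymethoxy)acetophenone F2. Isovanillin 1 is converted with MOMCl/iPr2NEt into 4-methoxy-3-(methoxymethoxy)benzaldehyde F3. Claisen–Schmidt condensation of F2 with F3 (KOH, EtOH/H2O, 25 °C) gives the protected chalcone F4. HCl in MeOH (40 °C) removes the three methoxymethyl groups to give the tetrahydroxychalcone F5. NaOAc in EtOH at reflux closes ring C by oxa-Michael addition to the racemic 6-geranyl flavanone F6, formed beside the 8-geranyl regioisomer F7. F6 is separated on silica and resolved by preparative HPLC on a cellulose-based chiral phase to give 18. This path gives up the regiocontrol and the enantiocontrol of the main route and relies on two separations.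

2. Step 3. Sulfenylation may occur at the enolisable C3 position or on the electron-rich ring B, or the chloride adduct may not eliminate cleanly.
Fallback (sets out from 5, returns at 7). α-Iodination of the enone (I2, pyridine, CH2Cl2, 0 → 25 °C) should give (S)-2-aryl-5-iodo-2,3-dihydro-4H-pyran-4-one F8. Carbon–sulfur cross-coupling with PhSH (Pd2(dba)3, Xantphos, iPr2NEt, dioxane, 80 °C) then gives 7. The C5–S bond is thus formed by coupling at a defined vinyl iodide instead of by electrophilic attack.

3. Step 2. The Mukaiyama aldol addition to the electron-rich aldehyde may be slow and the facial selectivity insufficient.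
Fallback (sets out from 2, returns at 5). Allylboration of 2 with B-allyldiisopinocampheylborane of the (+)-α-pinene series (Et2O, −78 °C; ethanolamine work-up), which attacks the Si face of aryl aldehydes, should give the (S)-homoallylic alcohol F9. Tsuji–Wacker oxidation (PdCl2, CuCl, O2, DMF/H2O) gives the (S)-β-hydroxy methyl ketone F10. Claisen formylation at the methyl group (LiN(SiMe3)2, 2.2 equiv, HCO2Et, THF, −78 °C) gives the hydroxymethylene ketone F11, which CF3CO2H in CH2Cl2 cyclises with loss of water to 5.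

Further compounds
F1 | step 8 | 3-geranyl-2,4,6-trihydroxyacetophenone | CC(=O)c1c(O)cc(O)c(C/C=C(\C)CCC=C(C)C)c1O
F2 | step 8 | 3-geranyl-2-hydroxy-4,6-bis(methoxymethoxy)acetophenone | CC(=O)c1c(OCOC)cc(OCOC)c(C/C=C(\C)CCC=C(C)C)c1O
F3 | step 8 | 4-methoxy-3-(methoxymethoxy)benzaldehyde | COCOc1cc(C=O)ccc1OC
F4 | step 8 | (E)-3'-geranyl-2'-hydroxy-4-methoxy-3,4',6'-tris(methoxymethoxy)chalcone | COCOc1cc(/C=C/C(=O)c2c(OCOC)cc(OCOC)c(C/C=C(\C)CCC=C(C)C)c2O)ccc1OC
F5 | step 8 | (E)-3'-geranyl-2',3,4',6'-tetrahydroxy-4-methoxychalcone | COc1ccc(/C=C/C(=O)c2c(O)cc(O)c(C/C=C(\C)CCC=C(C)C)c2O)cc1O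
F6 | step 8 | racemic 6-geranyl-3',5,7-trihydroxy-4'-methoxyflavanone | COc1ccc(C2CC(=O)c3c(cc(O)c(C/C=C(\C)CCC=C(C)C)c3O)O2)cc1O
F7 | step 8 | racemic 8-geranyl-3',5,7-trihydroxy-4'-methoxyflavanone | COc1ccc(C2CC(=O)c3c(O)cc(O)c(C/C=C(\C)CCC=C(C)C)c3O2)cc1O
F8 | step 3 | (S)-5-iodo-2-[4-methoxy-3-(triisopropylsilyloxy)phenyl]-2,3-dihydro-4H-pyran-4-one | COc1ccc([C@@H]2CC(=O)C(I)=CO2)cc1O[Si](C(C)C)(C(C)C)C(C)C
F9 | step 2 | (S)-1-[4-methoxy-3-(triisopropylsilyloxy)phenyl]but-3-en-1-ol | C=CC[C@H](O)c1ccc(OC)c(O[Si](C(C)C)(C(C)C)C(C)C)c1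
F10 | step 2 | (S)-4-hydroxy-4-[4-methoxy-3-(triisopropylsilyloxy)phenyl]butan-2-one | CC(=O)C[C@H](O)c1ccc(OC)c(O[Si](C(C)C)(C(C)C)C(C)C)c1
F11 | step 2 | (S)-1,5-dihydroxy-5-[4-methoxy-3-(triisopropylsilyloxy)phenyl]pent-1-en-3-one | OC=CC(=O)C[C@H](O)c1ccc(OC)c(O[Si](C(C)C)(C(C)C)C(C)C)c1
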